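## Structural features

The target is a 2,3-dihydrobenzofuran whose benzene ring is a fully substituted phloroglucinol. O1 sits on C7a, hydroxyls on C4 and C6, an acetyl group on C5 between them, and C7 carries a methylene bridge to C3' of a 6-ethyl-4-hydroxy-5-methyl-2H-pyran-2-one. C2 is the only stereocentre (R). It is an allylic ether carbon bearing a 6-methylhepta-1,5-dien-2-yl group, so a 1,1-disubstituted alkene stands directly on it and no neighbouring stereocentre can relay configuration. The fragile groups are the 1,5-diene (cation–olefin cyclisation under strong Brønsted or Lewis acid), the allylic aryl ether C2–O1 (ionisable by acid or by zerovalent palladium, which would erase the configuration), the acidic pyrone enol and the electron-rich ring. The real difficulty is regiochemical: three oxygens of common origin must take three different roles on a hexasubstituted ring, and one isolated stereocentre must be set beside an exocyclic alkene that must not migrate. The key step exploits that C4', C5' and C6' with their methyl and ethyl groups are the carbon chain of the methylketene dimer, while C2', C3', the bridging methylene, C7 and an ortho oxygen are the atoms C2, C3, C4, C4a, C8a and O1 of a chroman-2-one; the benzylpyrone is therefore the ring-switched isomer of a 3-acyl dihydrocoumarin. Because the switch unveils a single phenol ortho to the bridge, that oxygen is used here as O1, and an iodine placed beforehand on C8 of the lactone emerges on the future C3a next to it.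

## Logic of the disconnections

17 to 16. The two O–H bonds at C4 and C6 are reconnected as acetal O–CH2 bonds. These oxygens must stay masked to the end so that only the third oxygen can close the dihydrofuran, and the ortho acetyl group makes exactly these two acetals the easiest to cleave. The skeleton does not change, but all acid is confined to one short last step. The forward step must be fast at low acid strength so that the diene and the C2–O1 bond survive.

16 to 14 (through 15). The C5–C(acetyl) bond is cut. A Friedel–Crafts acetylation would destroy the diene and the acetals, so the acyl group comes in as a masked acyl anion by cross-coupling at a C5–I bond. This removes the ketone and leaves a simple aryl iodide. The coupling must run below the temperature at which zerovalent palladium ionises the allylic aryl ether, and enol ether 15 must hydrolyse before the acetals do.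

14 to 13. The C5–I bond is cut. C5 is the last aromatic C–H, so there is no regiochemical question on the ring. The electrophile must prefer the arene to the two alkenes and to the pyrone enol.

13 to 11 and 12. The C3–C3a and O1–C2 bonds are cut. C2, C3 and the whole side chain are the carbon skeleton of 12, so one annulation builds the ring, the stereocentre and the exocyclic alkene in its final position, with no epoxidation that must choose between two alkenes and no dehydration that must choose a direction. Ten carbons and the stereocentre disappear and the achiral 11 remains. The forward step needs aryl addition at the terminal vinyl carbon of 12, a single phenol next to the iodide (the reason for keeping the acetals), and ligand control of the C–O bond formation.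

11 to 5 and 8 (key step). The C3'–C4' and O1'–C2' bonds are cut. The pyrone with both alkyl groups collapses into the six-carbon lactone 8, and the arene returns to a bicyclic aryl lactone in which the future O1 is tied up and the other two oxygens are masked alike. The forward step needs C-acylation at the strained carbonyl of 8, tolerance of the aryl iodide and acetals, and complete translactonisation.

5 to 4 to 3 to 1 and 2. The C8–I bond is cut first; iodination is placed on the lactone because C8 is the only position ortho to one acetal oxygen and para to the other. Then the two acetal O–C bonds are cut, and finally C4–C4a and the lactone O1–C2. The symmetry of 1 makes the first C–C bond formation unambiguous; the forward steps must stop at mono-addition and mono-iodination.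

8 to 6 (through 7). The C3–C4 and O1–C2 bonds of the four-membered ring are cut, which is the head-to-tail dimerisation of two molecules of 7; each of them comes from one molecule of 6, so two molecules of 6 supply the six carbons of 8. The dimer's stereocentre is lost later, so no control is needed; the demand is only that the lactone dimer and not a polymer forms.

## Other disconnections considered

Alternative 1: The cut goes through C2–C3 and O1–C2, so that C2 arrives as the carbanion carbon of sulfonium ylide A2 and C3 as the methylene of an ortho-quinone methide released from sulfone A1. In the forward step a base expels sulfinate from A1, A2 adds to the methylene, and the C7a phenoxide displaces the sulfide inside a chiral hydrogen-bond donor, which should give ketone A3.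
- In its favour: the acetyl group is present from the start, only one phenol is free so the ring fusion is unambiguous, and no transition metal is used.
- Against it here: A3 holds its stereocentre alpha to a ketone. The basic conditions of its own formation, and above all the methylenation that must follow (which must also choose between two ketones), put the configuration at risk. C7 is still unsubstituted, so pyrone A4 has to be made separately and attached late through a one-carbon link, where double addition of the pyrone is a known hazard.
- Comparison: both plans make O1–C2 in the ring-forming step, but the chosen plan takes the side chain at the alkene oxidation level from 12, whereas this one needs an extra olefination. Mechanistically the alternative is the better in that zerovalent palladium never meets the allylic aryl ether, and it is also the better in placing the acetyl group without the three steps the chosen plan spends on it. On step economy it is the weaker: A1, A2 and A4 each need their own preparation, and about eleven to twelve steps are expected against nine.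

Alternative 2: The cut is C4'–C5' and O1'–C2', made at the end of the synthesis: the pyrone is assembled last on the finished dihydrobenzofuran from acid chloride A5 and silyl enol ether A6. In the forward step A6 is C-acylated by A5, the enol oxygen of the new 1,3-dicarbonyl unit attacks the aryl lactone, and the lactone opens to the C6 hydroxyl to give A7, from which the C4 acetate is then removed.
- In its favour: the translactonisation has the same driving force as in the chosen plan and is its equal there. The acidic pyrone is absent from all earlier steps, a real advantage over the chosen plan, which carries it through two iodinations and two palladium-catalysed steps. The released hydroxyl is fixed by the lactone.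
- Against it here: A5 is a malonyl-type chloride with an acidic C–H on the most sensitive substrate of the synthesis, and making and coupling it exposes the diene and the allylic ether to chlorinating agents, hydrogen chloride and Lewis acids. Silyl enol ethers can be O-acylated as well as C-acylated. The fused lactone must be built regioselectively onto the C6 oxygen although the C4 and C6 hydroxyls both flank the acetyl group and are hard to tell apart.
- Comparison: the chosen plan spends the ring switch early on a robust achiral lactone and lets it differentiate the oxygens; the alternative spends it late and needs the oxygens differentiated beforehand. The route is longer, since the dihydrobenzofuran with its stereocentre and acetyl group must exist first and three to four further steps then lead to A5.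

Alternative 3: The cut is C3–C3a and C7a–O1; aryl iodide A8 and epoxide A9 are joined under Pd(OAc)2, a phosphine and norbornene. In the forward step oxidative addition, norbornene insertion and ortho C–H palladation give a palladacycle that opens A9 at its CH2 terminus; after norbornene extrusion the alkoxide closes the ring by C–O reductive elimination to A10.
- In its favour: the C2 configuration is carried in from A9 and its C–O bond is never broken, so the absolute configuration does not depend on a chiral ligand performing on a crowded substrate. In this respect it is better than the chosen plan. The ring fusion is fixed by the positions of iodine and hydrogen, and there is no diene insertion regiochemistry to control.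
- Against it here: A9 needs two adjacent stereocentres, one of which is later destroyed. The silyl ether must become the exocyclic alkene by desilylation, oxidation to an alpha-aryloxy ketone and methylenation, with the epimerisation hazard of alternative 1. A10 still lacks the acetyl group and the pyrone, so the benzylic acetal must be unmasked beside two aryl acetals, activated and coupled with A4 (C- against O-alkylation), and C5 must be acylated late in the presence of the alkenes.
- Comparison: both plans use palladium to make C3–C3a and close the dihydrofuran in one step and are equals there. The chosen plan obtains ring, stereocentre and the complete side chain from 12 in that step, whereas the alternative needs about five more steps for the side chain and at least four more for the pyrone and acetyl group.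

Key step: step 5

Remark on the chemistry: the lactone enters the ring switch with iodine on C8 as a spectator (the iodine-free lactone 4 is its direct precursor), and the phenol unveiled by the switch is used as O1 on C7a; until the other two oxygens are told apart this is equivalent to reading it as the C6 hydroxyl, and it is the reading that fixes where the dihydrofuran closes.

## Route

Step 1
Reactants: 1 phloroglucinol (benzene-1,3,5-triol); 2 acrylic acid
Product: 3 5,7-dihydroxychroman-2-one
Conditions: Amberlyst-15, toluene/1,4-dioxane, reflux, Dean–Stark (1 in 1.5-fold excess)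
Reagents that add atoms: none
Why: Acid-catalysed Friedel–Crafts conjugate addition (hydroarylation) of the electron-rich ring to protonated acrylic acid, followed by lactonisation onto an ortho hydroxyl; the threefold symmetry of 1 makes the regiochemistry unique, and the excess of 1 should limit double addition.

Step 2
Reactants: 3 5,7-dihydroxychroman-2-one
Product: 4 5,7-bis(methoxymethoxy)chroman-2-one
Conditions: MOMCl (2.6 equiv), i-Pr2NEt (3 equiv), CH2Cl2, 0 °C → rt
Reagents that add atoms: chloromethyl methyl ether, COCCl
Why: Standard methoxymethylation of two unhindered, non-chelated phenols under a non-nucleophilic amine base, which should leave the aryl lactone intact.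

Step 3
Reactants: 4 5,7-bis(methoxymethoxy)chroman-2-one
Product: 5 8-iodo-5,7-bis(methoxymethoxy)chroman-2-one
Conditions: NIS (1.05 equiv), MeCN, rt, dark
Reagents that add atoms: N-iodosuccinimide, O=C1CCC(=O)N1I
Why: Electrophilic aromatic iodination; C8 is ortho to the C7 acetal oxygen and para to the C5 one, whereas C6 lies between two acetal groups and is para only to the weakly donating acyloxy oxygen, so substitution should go to C8, as in halogenation of 3,5-dialkoxytoluenes.

Step 4
Reactants: 6 propanoyl chloride (two molecules for each molecule of 8)
Product: 8 rac-(Z)-4-ethylidene-3-methyloxetan-2-one (methylketene dimer), via methylketene 7 (not isolated)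
Conditions: Et3N (1.05 equiv per 6), CH2Cl2, 0 °C → rt; pentane, filtration; distillation at reduced pressure
Reagents that add atoms: propanoyl chloride (the second molecule of 6, which enters as a second molecule of methylketene 7), CCC(=O)Cl
Why: Each molecule of 6 is dehydrochlorinated to the aldoketene 7, and two molecules of 7 combine in an amine-catalysed head-to-tail [2+2] dimerisation to the beta-lactone dimer, the same reaction type used to make alkylketene dimers from acid chlorides; the stereocentre of 8 is irrelevant because it becomes sp2 in the pyrone.

Step 5
Reactants: 5 8-iodo-5,7-bis(methoxymethoxy)chroman-2-one; 8 rac-(Z)-4-ethylidene-3-methyloxetan-2-one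
Product: 11 6-ethyl-4-hydroxy-3-{[2-hydroxy-3-iodo-4,6-bis(methoxymethoxy)phenyl]methyl}-5-methyl-2H-pyran-2-one, via lithium lactone enolate 9 (not isolated), via 3-acyl lactone 10 (not isolated)
Conditions: LiN(SiMe3)2 (1.1 equiv), THF, −78 °C; 8 (1.3 equiv) added slowly, −78 → −20 °C; then rt; aq. NH4Cl, 1 M HCl to pH 4, 0 °C
Reagents that add atoms: none
Why: LiN(SiMe3)2 converts 5 into enolate 9 at −78 °C, where the aryl ester does not yet extrude a ketene. C3 of 9 attacks the strained carbonyl of 8 with acyl–oxygen cleavage, a Claisen-type acylation by a ketene dimer (the known route from enolates to 3,5-diketo esters), forming C3'–C4'; the enolate set free is reprotonated internally to the stabilised tricarbonyl anion of 10. On warming, the oxygen of the ethyl ketone enolate adds to the aryl lactone carbonyl in a 6-exo-trig closure (O1'–C2'), the iodophenoxide leaves, and tautomerisation gives the pyronate; this is the known lactonisation of 3,5-diketo esters to 4-hydroxy-2-pyrones, eased by the aryloxide leaving group. No stereocentre is created, and the two stereogenic sp3 carbons of 10 become sp2. C-acylation over O-acylation should be secured by the lithium counterion at low temperature and by strain release on attack at the carbonyl carbon, and slow addition of 8 to the cold enolate should keep its acidic C3–H from quenching 9. A second acylation is not expected, because the pyronate is a weak nucleophile and the released phenoxide is protonated by the pyrandione (pKa near 5). The iodine on C8 is inert to the amide base and ends ortho to the new phenol.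

Step 6
Reactants: 11 6-ethyl-4-hydroxy-3-{[2-hydroxy-3-iodo-4,6-bis(methoxymethoxy)phenyl]methyl}-5-methyl-2H-pyran-2-one; 12 β-myrcene (7-methyl-3-methylideneocta-1,6-diene)
Product: 13 6-ethyl-4-hydroxy-5-methyl-3-{[(2R)-4,6-bis(methoxymethoxy)-2-(6-methylhepta-1,5-dien-2-yl)-2,3-dihydro-1-benzofuran-7-yl]methyl}-2H-pyran-2-one
Conditions: Pd2(dba)3·CHCl3 (5 mol %), chiral sulfinamide–monophosphine ligand (Sadphos type, 12 mol %), K2CO3 (3 equiv), 12 (3 equiv), toluene/DMF, 60 °C; work-up at pH 4
Reagents that add atoms: none
Why: Heck/Tsuji–Trost (Larock-type) heteroannulation of a 1,3-diene by an ortho-iodophenol: zerovalent palladium inserts into C–I, the aryl group adds to the terminal carbon of the monosubstituted vinyl group of 12 (C3–C3a), and the only ortho phenoxide attacks the internal terminus of the resulting η3-allyl complex in a 5-exo closure (O1–C2). The allyl complex can exchange faces through its unsubstituted CH2 terminus, so C2 is set in the C–O bond-forming step under control of the chiral ligand, whose antipode is chosen to give 2R. The trisubstituted alkene of 12 should not insert, and the exocyclic alkene is delivered in its final position.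

Step 7
Reactants: 13 6-ethyl-4-hydroxy-5-methyl-3-{[(2R)-4,6-bis(methoxymethoxy)-2-(6-methylhepta-1,5-dien-2-yl)-2,3-dihydro-1-benzofuran-7-yl]methyl}-2H-pyran-2-one
Product: 14 6-ethyl-4-hydroxy-3-{[(2R)-5-iodo-4,6-bis(methoxymethoxy)-2-(6-methylhepta-1,5-dien-2-yl)-2,3-dihydro-1-benzofuran-7-yl]methyl}-5-methyl-2H-pyran-2-one
Conditions: NIS (1.05 equiv), CH2Cl2/MeCN, −20 → 0 °C, dark
Reagents that add atoms: N-iodosuccinimide, O=C1CCC(=O)N1I
Why: Electrophilic aromatic iodination at the only remaining aromatic C–H, which is ortho to two acetal oxygens and para to O1; the isolated alkenes are far less nucleophilic than this ring, so one equivalent at low temperature should be selective. Iodine taken up at the already substituted C3' of the pyrone enol would give a 3-iodo-2,4-dione that is itself an iodonium donor, so it should be passed on to the arene and not accumulate.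

Step 8
Reactants: 14 6-ethyl-4-hydroxy-3-{[(2R)-5-iodo-4,6-bis(methoxymethoxy)-2-(6-methylhepta-1,5-dien-2-yl)-2,3-dihydro-1-benzofuran-7-yl]methyl}-5-methyl-2H-pyran-2-one
Product: 16 3-{[(2R)-5-acetyl-4,6-bis(methoxymethoxy)-2-(6-methylhepta-1,5-dien-2-yl)-2,3-dihydro-1-benzofuran-7-yl]methyl}-6-ethyl-4-hydroxy-5-methyl-2H-pyran-2-one, via 1-ethoxyvinyl arene 15 (not isolated)
Conditions: tributyl(1-ethoxyvinyl)stannane (1.5 equiv), Pd(PPh3)4 (10 mol %), CuI (20 mol %), CsF (2 equiv), DMF, 45 °C; filtration; then 1 M aq. HCl/THF, 0 °C, 15 min
Reagents that add atoms: tributyl(1-ethoxyvinyl)stannane, CCCC[Sn](CCCC)(CCCC)C(=C)OCC; water, O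
Why: Stille coupling of the aryl iodide with an alpha-alkoxyvinyl stannane as acetyl anion equivalent, accelerated by CuI and fluoride for the doubly ortho-substituted iodide, followed by brief hydrolysis of enol ether 15, which should be much faster than acetal cleavage. While the ketone is still masked the aryloxide on C2 is electron-rich and a poor leaving group, which should keep the allylic C2–O1 bond from ionising on zerovalent palladium at 45 °C.

Step 9
Reactants: 16 3-{[(2R)-5-acetyl-4,6-bis(methoxymethoxy)-2-(6-methylhepta-1,5-dien-2-yl)-2,3-dihydro-1-benzofuran-7-yl]methyl}-6-ethyl-4-hydroxy-5-methyl-2H-pyran-2-one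
Product: 17 3-{[(2R)-5-acetyl-4,6-dihydroxy-2-(6-methylhepta-1,5-dien-2-yl)-2,3-dihydro-1-benzofuran-7-yl]methyl}-6-ethyl-4-hydroxy-5-methyl-2H-pyran-2-one (target CNP0294086.1)
Conditions: 0.5 M HCl in MeOH/THF (4:1), 0 °C → rt
Reagents that add atoms: none
Why: Acid-catalysed acetal solvolysis; both acetals are ortho to the acetyl group and should cleave unusually fast through the hydrogen-bonded ortho-hydroxy ketone, so dilute acid at or below room temperature should spare the 1,5-diene and the allylic ether, and C2 is not touched.

## Compound list

1 | phloroglucinol (benzene-1,3,5-triol) | Oc1cc(O)cc(O)c1 | starting material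
2 | acrylic acid | C=CC(=O)O | starting material
3 | 5,7-dihydroxychroman-2-one | O=C1CCc2c(O)cc(O)cc2O1 | intermediate
4 | 5,7-bis(methoxymethoxy)chroman-2-one | O=C1CCc2c(OCOC)cc(OCOC)cc2O1 | intermediate
5 | 8-iodo-5,7-bis(methoxymethoxy)chroman-2-one | O=C1CCc2c(OCOC)cc(OCOC)c(I)c2O1 | intermediate
6 | propanoyl chloride | CCC(=O)Cl | starting material
7 | methylketene (prop-1-en-1-one; formed in the flask, not isolated) | CC=C=O | intermediate
8 | rac-(Z)-4-ethylidene-3-methyloxetan-2-one (methylketene dimer) | C/C=C1\OC(=O)C1C | intermediate
9 | lithium 8-iodo-5,7-bis(methoxymethoxy)-4H-chromen-2-olate (lactone enolate; not isolated) | [Li+].[O-]C1=CCc2c(OCOC)cc(OCOC)c(I)c2O1 | intermediate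
10 | 8-iodo-5,7-bis(methoxymethoxy)-3-(2-methyl-3-oxopentanoyl)chroman-2-one (present as its lithium enolate; not isolated) | CCC(=O)C(C)C(=O)C1Cc2c(OCOC)cc(OCOC)c(I)c2OC1=O | intermediate
11 | 6-ethyl-4-hydroxy-3-{[2-hydroxy-3-iodo-4,6-bis(methoxymethoxy)phenyl]methyl}-5-methyl-2H-pyran-2-one | CCc1oc(=O)c(Cc2c(O)c(I)c(OCOC)cc2OCOC)c(O)c1C | intermediate
12 | β-myrcene (7-methyl-3-methylideneocta-1,6-diene) | C=CC(=C)CCC=C(C)C | starting material
13 | 6-ethyl-4-hydroxy-5-methyl-3-{[(2R)-4,6-bis(methoxymethoxy)-2-(6-methylhepta-1,5-dien-2-yl)-2,3-dihydro-1-benzofuran-7-yl]methyl}-2H-pyran-2-one | C=C(CCC=C(C)C)[C@H]1Cc2c(OCOC)cc(OCOC)c(Cc3c(O)c(C)c(CC)oc3=O)c2O1 | intermediate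
14 | 6-ethyl-4-hydroxy-3-{[(2R)-5-iodo-4,6-bis(methoxymethoxy)-2-(6-methylhepta-1,5-dien-2-yl)-2,3-dihydro-1-benzofuran-7-yl]methyl}-5-methyl-2H-pyran-2-one | C=C(CCC=C(C)C)[C@H]1Cc2c(OCOC)c(I)c(OCOC)c(Cc3c(O)c(C)c(CC)oc3=O)c2O1 | intermediate
15 | 3-{[(2R)-5-(1-ethoxyethenyl)-4,6-bis(methoxymethoxy)-2-(6-methylhepta-1,5-dien-2-yl)-2,3-dihydro-1-benzofuran-7-yl]methyl}-6-ethyl-4-hydroxy-5-methyl-2H-pyran-2-one (not isolated) | C=C(CCC=C(C)C)[C@H]1Cc2c(OCOC)c(C(=C)OCC)c(OCOC)c(Cc3c(O)c(C)c(CC)oc3=O)c2O1 | intermediate
16 | 3-{[(2R)-5-acetyl-4,6-bis(methoxymethoxy)-2-(6-methylhepta-1,5-dien-2-yl)-2,3-dihydro-1-benzofuran-7-yl]methyl}-6-ethyl-4-hydroxy-5-methyl-2H-pyran-2-one | C=C(CCC=C(C)C)[C@H]1Cc2c(OCOC)c(C(C)=O)c(OCOC)c(Cc3c(O)c(C)c(CC)oc3=O)c2O1 | intermediate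
17 | 3-{[(2R)-5-acetyl-4,6-dihydroxy-2-(6-methylhepta-1,5-dien-2-yl)-2,3-dihydro-1-benzofuran-7-yl]methyl}-6-ethyl-4-hydroxy-5-methyl-2H-pyran-2-one | C=C(CCC=C(C)C)[C@H]1Cc2c(O)c(C(C)=O)c(O)c(Cc3c(O)c(C)c(CC)oc3=O)c2O1 | target

## Step count and least certain steps

Total step count: 9. Longest linear sequence: 8 steps (steps 1, 2, 3, 5, 6, 7, 8 and 9, from 1 to 17); step 4 is a one-step branch that supplies 8.

**Step 5 (key step).** The most likely failure is proton transfer from the acidic C3–H of 8 to enolate 9, which returns 5 and opens the way to Claisen self-condensation of the lactone; O-acylation or stalling at the open tricarbonyl stage are the other possibilities. Fallback: starting from 5, the chain is assembled stepwise. Claisen acylation of 5 (LiN(SiMe3)2, 2 equiv; N-methoxy-N-methylpropanamide) would give 8-iodo-5,7-bis(methoxymethoxy)-3-propanoylchroman-2-one F1. Double deprotonation with LiN(i-Pr)2 would give the dilithium dienediolate of the 3-propanoyl lactone F2, which is acylated at its terminal carbon by the same amide to reach 10; DBU then closes 10 to the pyrone, and the sequence rejoins the route at 11.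

**Step 6.** Three processes threaten this step: insertion of the 1,1-disubstituted alkene of 12 in place of the vinyl group, poor facial selectivity in the C–O bond formation on a crowded ring that also carries a coordinating pyronate, and reductive loss of iodine. Fallback: starting from 11, a ligand-free heteroannulation with 12 (Pd(OAc)2, NaHCO3, n-Bu4NCl, DMF, 80 °C) would give racemic 6-ethyl-4-hydroxy-5-methyl-3-{[4,6-bis(methoxymethoxy)-2-(6-methylhepta-1,5-dien-2-yl)-2,3-dihydro-1-benzofuran-7-yl]methyl}-2H-pyran-2-one F3. Its enantiomers are separated by preparative chromatography on a chiral stationary phase, and the (2R) enantiomer rejoins the route at 13.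

**Step 8.** Ionisation of the allylic C2–O1 bond by zerovalent palladium would erode the configuration or open the ring, and slow transmetalation at the hindered iodide would favour reduction. Fallback without palladium: starting from 14, i-PrMgCl·LiCl (2.2 equiv, THF, −20 °C; the first equivalent deprotonates the pyrone) performs iodine–magnesium exchange to the arylmagnesium chloride chloromagnesium pyronate F4. Addition to acetaldehyde gives the carbinol 6-ethyl-4-hydroxy-3-{[(2R)-5-(1-hydroxyethyl)-4,6-bis(methoxymethoxy)-2-(6-methylhepta-1,5-dien-2-yl)-2,3-dihydro-1-benzofuran-7-yl]methyl}-5-methyl-2H-pyran-2-one F5 as a mixture of carbinol epimers, and oxidation with Dess–Martin periodinane rejoins the route at 16.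

**Step 9.** Acid-promoted cyclisation or methanol addition at the 1,5-diene, or ionisation of the allylic ether (now a better leaving group, since the aryloxide is para to the acetyl group), could compete with acetal cleavage. Fallback without protic acid: starting from 16, TMSOTf and 2,2′-bipyridyl in CH2Cl2 at 0 °C exchange the acetals for silyl ethers and silylate the pyrone, giving the tris(trimethylsilyl) ether of the target F6; K2CO3 in MeOH then removes the silyl groups and the sequence arrives at 17.

**Step 3.** Iodination at C6 or twofold iodination would give mixtures that are hard to separate. Fallback: starting from 4, the order of iodination and ring switch is inverted. The conditions of step 5 applied to 4 would lead through lithium 5,7-bis(methoxymethoxy)-4H-chromen-2-olate F7 and 5,7-bis(methoxymethoxy)-3-(2-methyl-3-oxopentanoyl)chroman-2-one F8 to 6-ethyl-4-hydroxy-3-{[2-hydroxy-4,6-bis(methoxymethoxy)phenyl]methyl}-5-methyl-2H-pyran-2-one F9. The free phenol of this product is then iodinated under amine-mediated, ortho-selective conditions (NIS, i-Pr2NH cat., CH2Cl2, −40 °C), which should favour its only free ortho carbon over the para carbon between the two acetals, and the sequence rejoins the route at 11.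

## Further compounds

F1 | step 5 | 8-iodo-5,7-bis(methoxymethoxy)-3-propanoylchroman-2-one | CCC(=O)C1Cc2c(OCOC)cc(OCOC)c(I)c2OC1=O
F2 | step 5 | dilithium dienediolate of the 3-propanoyl lactone | CC=C([O-])C1=C([O-])Oc2c(I)c(OCOC)cc(OCOC)c2C1.[Li+].[Li+]
F3 | step 6 | racemic 6-ethyl-4-hydroxy-5-methyl-3-{[4,6-bis(methoxymethoxy)-2-(6-methylhepta-1,5-dien-2-yl)-2,3-dihydro-1-benzofuran-7-yl]methyl}-2H-pyran-2-one | C=C(CCC=C(C)C)C1Cc2c(OCOC)cc(OCOC)c(Cc3c(O)c(C)c(CC)oc3=O)c2O1
F4 | step 8 | arylmagnesium chloride chloromagnesium pyronate from 14 | C=C(CCC=C(C)C)[C@H]1Cc2c(OCOC)c([Mg]Cl)c(OCOC)c(Cc3c(O[Mg]Cl)c(C)c(CC)oc3=O)c2O1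
F5 | step 8 | 6-ethyl-4-hydroxy-3-{[(2R)-5-(1-hydroxyethyl)-4,6-bis(methoxymethoxy)-2-(6-methylhepta-1,5-dien-2-yl)-2,3-dihydro-1-benzofuran-7-yl]methyl}-5-methyl-2H-pyran-2-one (carbinol epimers) | C=C(CCC=C(C)C)[C@H]1Cc2c(OCOC)c(C(C)O)c(OCOC)c(Cc3c(O)c(C)c(CC)oc3=O)c2O1
F6 | step 9 | tris(trimethylsilyl) ether of the target (both phenols and the pyrone hydroxyl silylated) | C=C(CCC=C(C)C)[C@H]1Cc2c(O[Si](C)(C)C)c(C(C)=O)c(O[Si](C)(C)C)c(Cc3c(O[Si](C)(C)C)c(C)c(CC)oc3=O)c2O1
F7 | step 3 | lithium 5,7-bis(methoxymethoxy)-4H-chromen-2-olate | [Li+].[O-]C1=CCc2c(OCOC)cc(OCOC)cc2O1
F8 | step 3 | 5,7-bis(methoxymethoxy)-3-(2-methyl-3-oxopentanoyl)chroman-2-one | CCC(=O)C(C)C(=O)C1Cc2c(OCOC)cc(OCOC)cc2OC1=O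
F9 | step 3 | 6-ethyl-4-hydroxy-3-{[2-hydroxy-4,6-bis(methoxymethoxy)phenyl]methyl}-5-methyl-2H-pyran-2-one | CCc1oc(=O)c(Cc2c(O)cc(OCOC)cc2OCOC)c(O)c1C
A1 | alternative 1 | 1-[4-hydroxy-2,6-bis(methoxymethoxy)-3-{[(4-methylphenyl)sulfonyl]methyl}phenyl]ethan-1-one | CC(=O)c1c(OCOC)cc(O)c(CS(=O)(=O)c2ccc(C)cc2)c1OCOC
A2 | alternative 1 | dimethylsulfonium 6-methyl-2-oxohept-5-en-1-ylide | C[S+](C)[CH-]C(=O)CCC=C(C)C
A3 | alternative 1 | 1-[(2R)-5-acetyl-4,6-bis(methoxymethoxy)-2,3-dihydro-1-benzofuran-2-yl]-5-methylhex-4-en-1-one | CC(C)=CCCC(=O)[C@H]1Cc2c(OCOC)c(C(C)=O)c(OCOC)cc2O1
A4 | alternative 1 | 6-ethyl-4-hydroxy-5-methyl-2H-pyran-2-one | CCc1oc(=O)cc(O)c1C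
A5 | alternative 2 | acid chloride in which the C6 oxygen and the C7 methylene of the (2R)-4-acetoxy-5-acetyl-2-(6-methylhepta-1,5-dien-2-yl)-2,3-dihydrobenzofuran are tied into a 2-oxochroman ring bearing COCl on its C3 | C=C(CCC=C(C)C)[C@H]1Cc2c(OC(C)=O)c(C(C)=O)c3OC(=O)C(C(=O)Cl)Cc3c2O1
A6 | alternative 2 | (Z)-trimethyl(pent-2-en-3-yloxy)silane | C/C=C(/CC)O[Si](C)(C)C
A7 | alternative 2 | (2R)-5-acetyl-7-[(6-ethyl-4-hydroxy-5-methyl-2-oxo-2H-pyran-3-yl)methyl]-6-hydroxy-2-(6-methylhepta-1,5-dien-2-yl)-2,3-dihydro-1-benzofuran-4-yl acetate | C=C(CCC=C(C)C)[C@H]1Cc2c(OC(C)=O)c(C(C)=O)c(O)c(Cc3c(O)c(C)c(CC)oc3=O)c2O1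
A8 | alternative 3 | 1-iodo-3,5-bis(methoxymethoxy)-2-[(methoxymethoxy)methyl]benzene | COCOCc1c(I)cc(OCOC)cc1OCOC
A9 | alternative 3 | tert-butyldimethyl{[(1S)-5-methyl-1-[(2R)-oxiran-2-yl]hex-4-en-1-yl]oxy}silane | CC(C)=CCC[C@H](O[Si](C)(C)C(C)(C)C)[C@H]1CO1
A10 | alternative 3 | (2R)-2-[(1S)-1-(tert-butyldimethylsilyloxy)-5-methylhex-4-en-1-yl]-4,6-bis(methoxymethoxy)-7-[(methoxymethoxy)methyl]-2,3-dihydro-1-benzofuran | CC(C)=CCC[C@H](O[Si](C)(C)C(C)(C)C)[C@H]1Cc2c(OCOC)cc(OCOC)c(COCOC)c2O1
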